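**Retrosynthetic overview**

1. The ten-membered ring is opened last at C2–C3 (Nozaki–Hiyama–Kishi closure of a Z-vinyl iodide onto a C2 aldehyde). The seco chain is cut at C9–C10 into a ring-A allylboronate 31 (from (S)-carvone, which supplies C14 and directs C1) and lactone aldehyde 23; a chair allylboration sets C9/C10 and places C11=C12.
2. γ-Lactone (O, C19, C17, C8, C7): O–C7 and C19–C17 are both cut. CO2 serves as a one-carbon linchpin between a C17 carbanion and a C7 allyl-cation terminus in the open-chain sulfide diol 15 (C8 from a Sharpless epoxidation).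
3. Enabling feature: C17 is β to the tertiary C8 hydroxyl, so it can be held as a β-oxido alkyllithium. The lactone oxygen on C7 is allylic to C5=C6: C7–C6=C5 is an allyl triad whose far end C5 carries C16 and C4. On the lactone, C6 and the C18 methyl both sit trans to C9, the thermodynamic arrangement.
4. Ring order: ring A is carried intact from carvone; the γ-lactone is closed in step 13; the ten-membered carbocycle is closed last (step 28).

Key step: step 13

Remark: briarane locants of the target are used throughout (C17 carries methyl C18 and carbonyl C19; C16 is the hydroxymethyl on C5). Centres that a later step destroys (C5 in 15–17, C6 in 26) are carried as mixtures.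

**Fragment B (lactone aldehyde 23)**

Step 1
Reactants: 1 (E)-but-2-enal
Product: 2 (Z)-2-iodobut-2-enal
Conditions: I2, K2CO3, DMAP (cat.), THF/H2O, 23 °C
Reagents that add atoms: iodine, II
Why: α-Iodination of the enal (conjugate addition of DMAP, iodination of the enolate, E1cB loss of DMAP) should give the thermodynamic Z isomer with methyl trans to formyl.

Step 2
Reactants: 2 (Z)-2-iodobut-2-enal
Product: 3 (Z)-2-iodobut-2-en-1-ol
Conditions: NaBH4, CeCl3·7H2O, MeOH, 0 °C
Reagents that add atoms: none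
Why: Luche 1,2-reduction leaves the vinyl iodide and the olefin geometry untouched.

Step 3
Reactants: 3 (Z)-2-iodobut-2-en-1-ol; 4 ethynyl(trimethyl)silane
Product: 5 (E)-2-[(trimethylsilyl)ethynyl]but-2-en-1-ol
Conditions: Pd(PPh3)2Cl2 (2 mol %), CuI (4 mol %), Et3N, THF, 23 °C
Reagents that add atoms: none
Why: Sonogashira coupling proceeds with retention of olefin geometry, so the methyl group ends trans to the hydroxymethyl group.

Step 4
Reactants: 5 enynol
Product: 6 [(2S,3S)-3-methyl-2-[(trimethylsilyl)ethynyl]oxiran-2-yl]methanol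
Conditions: Ti(Oi-Pr)4 (10 mol %), L-(+)-diethyl tartrate (12 mol %), t-BuOOH, 4 Å molecular sieves, CH2Cl2, −20 °C
Reagents that add atoms: tert-butyl hydroperoxide, CC(C)(C)OO
Why: Katsuki–Sharpless asymmetric epoxidation; the L-(+)-tartrate catalyst should deliver oxygen to the face that gives the (2S,3S)-epoxy alcohol, as for other E-3-substituted allylic alcohols, which sets C8 by reagent control.

Step 5
Reactants: 6 epoxy alcohol
Product: 7 (2S,3R)-3-(phenylsulfanyl)-2-[(trimethylsilyl)ethynyl]butane-1,2-diol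
Conditions: PhSH, Ti(Oi-Pr)4 (1.5 equiv), CH2Cl2, 23 °C
Reagents that add atoms: benzenethiol, Sc1ccccc1
Why: Titanium-mediated opening of the 2,3-epoxy alcohol should occur at the secondary carbon (C17) with inversion, leaving the tertiary C8–O bond and its configuration intact.

Step 6
Reactants: 7 sulfide diol
Product: 8 primary TBS ether of 7
Conditions: t-BuMe2SiCl, imidazole, CH2Cl2, 0 °C
Reagents that add atoms: tert-butyl(chloro)dimethylsilane, CC(C)(C)[Si](C)(C)Cl
Why: Selective silylation of the primary hydroxyl (C9) keeps the tertiary C8 hydroxyl free for later use as an alkoxide.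

Step 7
Reactants: 8 silyl ether
Product: 9 terminal alkyne
Conditions: K2CO3 (cat.), MeOH, 0 to 23 °C
Reagents that add atoms: none
Why: Methanolysis cleaves the alkynyl C–Si bond only; the silyl ether and the β-hydroxy sulfide are stable.

Step 8
Reactants: 9 terminal alkyne
Product: 10 (E)-vinylstannane
Conditions: Bu3SnH, Pd(PPh3)2Cl2 (2 mol %), THF, 0 °C
Reagents that add atoms: tributylstannane, CCCC[SnH](CCCC)CCCC
Why: Palladium-catalysed syn-hydrostannation should place tin on the terminal carbon, remote from the quaternary carbinol, and so give the E olefin (C6=C7).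

Step 9
Reactants: 11 methyl 2-hydroxyacetate
Product: 12 methyl 2-[tri(propan-2-yl)silyloxy]acetate
Conditions: i-Pr3SiCl, imidazole, DMF, 23 °C
Reagents that add atoms: chlorotri(propan-2-yl)silane, CC(C)[Si](Cl)(C(C)C)C(C)C
Why: Standard silylation; the robust TIPS group is chosen to outlast the TBS ether on C9.

Step 10
Reactants: 12 silyloxy ester
Product: 13 N-methoxy-N-methyl-2-[tri(propan-2-yl)silyloxy]acetamide
Conditions: MeNHOMe·HCl, i-PrMgCl, THF, −20 °C
Reagents that add atoms: N,O-dimethylhydroxylamine hydrochloride, CNOC.Cl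
Why: Aminolysis of the ester by the chloromagnesium amide gives the Weinreb amide.

Step 11
Reactants: 13 Weinreb amide; 4 ethynyl(trimethyl)silane
Product: 14 1-[tri(propan-2-yl)silyloxy]-4-(trimethylsilyl)but-3-yn-2-one
Conditions: n-BuLi, THF, −78 °C; then 13; aqueous NH4Cl
Reagents that add atoms: none
Why: Acylation of the lithium acetylide by the Weinreb amide stops at the ketone because the chelated tetrahedral intermediate persists until work-up.

Step 12
Reactants: 10 vinylstannane; 14 ynone
Product: 15 sulfide diol (C5 epimers)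
Conditions: n-BuLi (2.1 equiv), THF, −78 °C; CeCl3; then 14, −78 °C; aqueous NH4Cl
Reagents that add atoms: none
Why: Tin–lithium exchange with retention gives the E-vinyllithium (as its alkoxide), and the organocerium derived from it should add 1,2 to the ynone without enolization; the new C5 carbinol configuration is irrelevant.

Step 13
Reactants: 15 sulfide diol
Product: 18 γ-lactone (C17 epimers), via trilithio species 16 (not isolated), via hydroxy acid 17 (not isolated)
Conditions: n-BuLi (2.0 equiv), THF, −78 °C; lithium 4,4′-di-tert-butylbiphenylide (LiDBB, 2.2 equiv), −78 °C; CO2 (g), −78 to 0 °C; then CF3CO2H (excess), CH2Cl2, 0 °C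
Reagents that add atoms: carbon dioxide, O=C=O
Why: After both hydroxyls are lithiated, LiDBB cleaves the C17–S bond by two one-electron transfers to give the β-oxido alkyllithium 16 (loss of Li2O is slow at −78 °C), and C17 attacks CO2 to form C17–C19; on acidification the allylic and propargylic tertiary C5 hydroxyl of 17 ionizes and the carboxyl oxygen captures the allyl cation at C7, forming O–C7 with shift of the olefin to C5=C6. The closest known reaction types are the carbonation of β-oxido organolithiums made by reductive lithiation and the acid- or Re2O7-promoted transpositive cyclization of allylic alcohols onto pendant nucleophiles. The γ-lactone (O, C19, C17, C8, C7) closes in a 5-exo mode onto the allyl-cation terminus, and the E geometry of C6=C7 in 15 forbids both the seven-membered lactone at C5 and the dihydrofuran from O8. C7 is controlled by the quaternary C8 (the C6 chain goes trans to the bulky C9 silyloxymethyl and cis to OH, and reversible ionization allows correction), C8 is inherited from step 4, and C17 forms as a mixture that step 14 corrects. C5=C6 should form E (slim alkynyl cis to C7, silyloxymethyl trans) through allylic-strain control in the ionizing conformer and through thermodynamics. The step needs C–S cleavage to outrun electron transfer to the silylalkyne and ionization at C5 rather than C8; the weak C–S bond at low temperature and the double activation of C5 (against the inductively deactivated C8) should secure both.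

Step 14
Reactants: 18 γ-lactone (C17 epimers)
Product: 19 (3R,4R,5S)-lactone (17R)
Conditions: DBU (0.3 equiv), toluene, 23 °C
Reagents that add atoms: none
Why: Equilibration through the lactone enolate should favour the C18 methyl trans to the bulky C9 substituent on C8 (cis to OH), which is the 17R configuration.

Step 15
Reactants: 19 lactone
Product: 20 iodoalkyne
Conditions: N-iodosuccinimide, AgNO3 (10 mol %), acetone, 23 °C, dark
Reagents that add atoms: N-iodosuccinimide, O=C1CCC(=O)N1I
Why: Silver-catalysed iododesilylation converts the alkynylsilane directly into the 1-iodoalkyne; the tertiary alcohol and the silyl ethers are inert.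

Step 16
Reactants: 20 iodoalkyne
Product: 21 (1E,3Z)-iododiene lactone
Conditions: 2-nitrobenzenesulfonohydrazide, Et3N, THF/i-PrOH, 23 °C
Reagents that add atoms: none
Why: Diimide generated in the flask reduces the iodoalkyne by syn hydrogen transfer to the Z-vinyl iodide (C3=C4); the trisubstituted C5=C6 olefin is too hindered to react.

Step 17
Reactants: 21 iododiene lactone
Product: 22 diol (C9 hydroxymethyl free)
Conditions: HF·pyridine, pyridine, THF, 0 °C
Reagents that add atoms: none
Why: Buffered fluoride removes the TBS ether much faster than the TIPS ether and does not ionize the allylic lactone C7–O bond.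

Step 18
Reactants: 22 diol
Product: 23 lactone aldehyde (C9 formyl)
Conditions: TEMPO (cat.), PhI(OAc)2, CH2Cl2, 23 °C
Reagents that add atoms: none
Why: Oxoammonium oxidation takes the primary alcohol to the aldehyde; the tertiary C8 hydroxyl cannot be oxidized and there is no α-hydrogen to epimerize.

**Fragment A (ring-A allylboronate 31)**

Step 19
Reactants: 24 (S)-carvone
Product: 26 6-(dimethoxymethyl)carvone (C6 epimers), via silyl dienol ether 25 (not isolated)
Conditions: LiN(i-Pr)2, THF, −78 °C; Me3SiCl; then HC(OMe)3, Me3SiOTf (cat.), CH2Cl2, −78 °C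
Reagents that add atoms: trimethyl orthoformate, COC(OC)OC
Why: Kinetic α′-deprotonation and O-silylation, then a Mukaiyama-type alkylation of the silyl dienol ether with the orthoformate, install the masked C2 aldehyde.

Step 20
Reactants: 26 acetal enone
Product: 27 (5R,6R)-6-(dimethoxymethyl)-2,6-dimethyl-5-(prop-1-en-2-yl)cyclohex-2-en-1-one
Conditions: LiN(i-Pr)2, THF, −78 °C; MeI, DMPU, −78 to −40 °C
Reagents that add atoms: iodomethane, CI
Why: The α′-enolate should be methylated anti to the adjacent isopropenyl group, which sets C1 with the methyl trans and the C2 carbon cis to the future C14 oxygen.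

Step 21
Reactants: 27 quaternary enone
Product: 28 (1S,2R)-2-(dimethoxymethyl)-2,4-dimethyl-3-oxocyclohex-4-en-1-yl acetate
Conditions: O3, CH2Cl2/MeOH, −78 °C; then Ac2O, Et3N, DMAP (cat.), −78 to 23 °C
Reagents that add atoms: ozone, [O-][O+]=O; methanol, CO
Why: The electron-rich isopropenyl group is ozonized in preference to the enone olefin, and Criegee rearrangement of the acylated methoxy hydroperoxide (C-to-O shift with retention) gives the C14 acetate.

Step 22
Reactants: 28 acetoxy enone
Product: 29 (1S,2R,3R)-allylic alcohol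
Conditions: NaBH4, CeCl3·7H2O, MeOH, −78 °C
Reagents that add atoms: none
Why: In this Luche reduction, hydride should attack C10 from the face of the C1 methyl, away from the cis-disposed dimethoxymethyl and acetoxy groups, placing the hydroxyl cis to them.

Step 23
Reactants: 29 allylic alcohol
Product: 30 allylic methyl carbonate
Conditions: ClCO2Me, pyridine, DMAP (cat.), CH2Cl2, 0 °C
Reagents that add atoms: methyl chloroformate, COC(Cl)=O
Why: Acylation of the secondary allylic alcohol provides the leaving group for allylic substitution.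

Step 24
Reactants: 30 allylic carbonate
Product: 31 (1S,2R,5S)-allylboronate
Conditions: bis(pinacolato)diboron, CuCl (5 mol %), Xantphos (5 mol %), KOt-Bu (10 mol %), THF, 23 °C
Reagents that add atoms: bis(pinacolato)diboron, CC1(C)OB(OC1(C)C)B1OC(C)(C)C(C)(C)O1
Why: Copper-catalysed γ-selective anti-SN2′ borylation should place boron on C12 on the face opposite the carbonate (the methyl face) and move the olefin to C10=C11.

**Union and end game**

Step 25
Reactants: 31 allylboronate; 23 lactone aldehyde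
Product: 32 homoallylic alcohol (9S,10S)
Conditions: toluene, 4 Å molecular sieves, 23 to 60 °C; then pH 7 buffer
Reagents that add atoms: none
Why: Allylboration through a closed six-membered chair transition state forms C9–C10 on the boron-bearing face of C10 (trans to the C2 branch) with the aldehyde substituent equatorial; the ring-fixed Z allyl geometry gives the syn (9S,10S) pair and the olefin returns to C11=C12.

Step 26
Reactants: 32 homoallylic alcohol
Product: 33 C9 acetate
Conditions: Ac2O, DMAP, Et3N, CH2Cl2, 23 °C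
Reagents that add atoms: acetic anhydride, CC(=O)OC(C)=O
Why: The secondary C9 hydroxyl is acylated while the tertiary C8 hydroxyl stays free.

Step 27
Reactants: 33 acetal
Product: 34 C2 aldehyde
Conditions: PPTS (cat.), acetone/H2O, 50 °C
Reagents that add atoms: water, O
Why: Mild acid hydrolysis of the dimethyl acetal frees the non-enolizable neopentyl aldehyde; esters, TIPS ether and vinyl iodide should survive.

Step 28
Reactants: 34 iodo aldehyde
Product: 35 macrocyclic allylic alcohol (2S)
Conditions: CrCl2 (10 equiv), NiCl2 (1 mol %), DMSO/THF, 23 °C, 2 mM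
Reagents that add atoms: none
Why: Nozaki–Hiyama–Kishi reaction: the Z-alkenylchromium formed with retention adds chemoselectively to the aldehyde and closes the ten-membered ring at C2–C3; attack on the aldehyde face syn to the C1 methyl, held by the trans ring fusion, should give the 2S alcohol.

Step 29
Reactants: 35 macrocyclic alcohol
Product: 36 triacetate TIPS ether
Conditions: Ac2O, DMAP (cat.), pyridine, CH2Cl2, 0 to 23 °C
Reagents that add atoms: acetic anhydride, CC(=O)OC(C)=O
Why: Acetylation of the secondary allylic C2 hydroxyl; the tertiary C8 hydroxyl should not react.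

Step 30
Reactants: 36 triacetate TIPS ether
Product: 37 target CNP0215504.2
Conditions: HF·pyridine, THF, 0 to 23 °C
Reagents that add atoms: none
Why: Fluoride cleaves the primary allylic TIPS ether; acetates, lactone and tertiary alcohol are stable to it.

**Compound list**

1 | (E)-but-2-enal | C/C=C/C=O | starting material
2 | (Z)-2-iodobut-2-enal | C/C=C(\I)C=O | intermediate
3 | (Z)-2-iodobut-2-en-1-ol | C/C=C(\I)CO | intermediate
4 | ethynyl(trimethyl)silane | C#C[Si](C)(C)C | starting material
5 | (E)-2-[(trimethylsilyl)ethynyl]but-2-en-1-ol | C/C=C(/CO)C#C[Si](C)(C)C | intermediate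
6 | [(2S,3S)-3-methyl-2-[(trimethylsilyl)ethynyl]oxiran-2-yl]methanol | C[C@@H]1O[C@@]1(C#C[Si](C)(C)C)CO | intermediate
7 | (2S,3R)-3-(phenylsulfanyl)-2-[(trimethylsilyl)ethynyl]butane-1,2-diol | C[C@@H](Sc1ccccc1)[C@@](C#C[Si](C)(C)C)(O)CO | intermediate
8 | (2S,3R)-1-[(tert-butyldimethylsilyl)oxy]-3-(phenylsulfanyl)-2-[(trimethylsilyl)ethynyl]butan-2-ol | C[C@@H](Sc1ccccc1)[C@@](C#C[Si](C)(C)C)(O)CO[Si](C)(C)C(C)(C)C | intermediate
9 | (2S,3R)-1-[(tert-butyldimethylsilyl)oxy]-2-ethynyl-3-(phenylsulfanyl)butan-2-ol | C[C@@H](Sc1ccccc1)[C@@](C#C)(O)CO[Si](C)(C)C(C)(C)C | intermediate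
10 | (1E,3S,4R)-3-{[(tert-butyldimethylsilyl)oxy]methyl}-4-(phenylsulfanyl)-1-(tributylstannyl)pent-1-en-3-ol | C[C@@H](Sc1ccccc1)[C@@](/C=C/[Sn](CCCC)(CCCC)CCCC)(O)CO[Si](C)(C)C(C)(C)C | intermediate
11 | methyl 2-hydroxyacetate | COC(=O)CO | starting material
12 | methyl 2-[tri(propan-2-yl)silyloxy]acetate | COC(=O)CO[Si](C(C)C)(C(C)C)C(C)C | intermediate
13 | N-methoxy-N-methyl-2-[tri(propan-2-yl)silyloxy]acetamide | CON(C)C(=O)CO[Si](C(C)C)(C(C)C)C(C)C | intermediate
14 | 1-[tri(propan-2-yl)silyloxy]-4-(trimethylsilyl)but-3-yn-2-one | C[Si](C)(C)C#CC(=O)CO[Si](C(C)C)(C(C)C)C(C)C | intermediate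
15 | (4E,6S,7R)-6-{[(tert-butyldimethylsilyl)oxy]methyl}-7-(phenylsulfanyl)-3-{[tri(propan-2-yl)silyloxy]methyl}-1-(trimethylsilyl)oct-4-en-1-yne-3,6-diol, both C3 epimers (C3 of this name is briarane C5) | C[C@@H](Sc1ccccc1)[C@@](/C=C/C(O)(CO[Si](C(C)C)(C(C)C)C(C)C)C#C[Si](C)(C)C)(O)CO[Si](C)(C)C(C)(C)C | intermediate
16 | trilithio species: the C17-lithio dilithium dialkoxide formed from 15 by loss of the phenylsulfanyl group | CC([Li])[C@@](/C=C/C(O[Li])(CO[Si](C(C)C)(C(C)C)C(C)C)C#C[Si](C)(C)C)(O[Li])CO[Si](C)(C)C(C)(C)C | intermediate (not isolated)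
17 | (3R,4E)-3-{[(tert-butyldimethylsilyl)oxy]methyl}-3,6-dihydroxy-2-methyl-6-{[tri(propan-2-yl)silyloxy]methyl}-8-(trimethylsilyl)oct-4-en-7-ynoic acid, C2 and C6 epimers | CC(C(O)=O)[C@@](/C=C/C(O)(CO[Si](C(C)C)(C(C)C)C(C)C)C#C[Si](C)(C)C)(O)CO[Si](C)(C)C(C)(C)C | intermediate (not isolated)
18 | (4R,5S)-4-{[(tert-butyldimethylsilyl)oxy]methyl}-4-hydroxy-3-methyl-5-[(1E)-2-{[tri(propan-2-yl)silyloxy]methyl}-4-(trimethylsilyl)but-1-en-3-yn-1-yl]oxolan-2-one, both C3 (C17) epimers | C[Si](C)(C)C#C\C(CO[Si](C(C)C)(C(C)C)C(C)C)=C/[C@@H]1OC(=O)C(C)[C@@]1(O)CO[Si](C)(C)C(C)(C)C | intermediate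
19 | (3R,4R,5S)-4-{[(tert-butyldimethylsilyl)oxy]methyl}-4-hydroxy-3-methyl-5-[(1E)-2-{[tri(propan-2-yl)silyloxy]methyl}-4-(trimethylsilyl)but-1-en-3-yn-1-yl]oxolan-2-one | C[Si](C)(C)C#C\C(CO[Si](C(C)C)(C(C)C)C(C)C)=C/[C@@H]1OC(=O)[C@H](C)[C@@]1(O)CO[Si](C)(C)C(C)(C)C | intermediate
20 | (3R,4R,5S)-4-{[(tert-butyldimethylsilyl)oxy]methyl}-4-hydroxy-5-[(1E)-4-iodo-2-{[tri(propan-2-yl)silyloxy]methyl}but-1-en-3-yn-1-yl]-3-methyloxolan-2-one | IC#C\C(CO[Si](C(C)C)(C(C)C)C(C)C)=C/[C@@H]1OC(=O)[C@H](C)[C@@]1(O)CO[Si](C)(C)C(C)(C)C | intermediate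
21 | (3R,4R,5S)-4-{[(tert-butyldimethylsilyl)oxy]methyl}-4-hydroxy-5-[(1E,3Z)-4-iodo-2-{[tri(propan-2-yl)silyloxy]methyl}buta-1,3-dien-1-yl]-3-methyloxolan-2-one | I/C=C\C(CO[Si](C(C)C)(C(C)C)C(C)C)=C/[C@@H]1OC(=O)[C@H](C)[C@@]1(O)CO[Si](C)(C)C(C)(C)C | intermediate
22 | (3R,4R,5S)-4-hydroxy-4-(hydroxymethyl)-5-[(1E,3Z)-4-iodo-2-{[tri(propan-2-yl)silyloxy]methyl}buta-1,3-dien-1-yl]-3-methyloxolan-2-one | I/C=C\C(CO[Si](C(C)C)(C(C)C)C(C)C)=C/[C@@H]1OC(=O)[C@H](C)[C@@]1(O)CO | intermediate
23 | (2S,3S,4R)-3-hydroxy-2-[(1E,3Z)-4-iodo-2-{[tri(propan-2-yl)silyloxy]methyl}buta-1,3-dien-1-yl]-4-methyl-5-oxooxolane-3-carbaldehyde | I/C=C\C(CO[Si](C(C)C)(C(C)C)C(C)C)=C/[C@@H]1OC(=O)[C@H](C)[C@@]1(O)C=O | intermediate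
24 | (S)-carvone, (5S)-2-methyl-5-(prop-1-en-2-yl)cyclohex-2-en-1-one | CC1=CC[C@@H](CC1=O)C(C)=C | starting material
25 | trimethyl{[(3S)-6-methyl-3-(prop-1-en-2-yl)cyclohexa-1,5-dien-1-yl]oxy}silane | CC1=CC[C@H](C(C)=C)C=C1O[Si](C)(C)C | intermediate (not isolated)
26 | (5S)-6-(dimethoxymethyl)-2-methyl-5-(prop-1-en-2-yl)cyclohex-2-en-1-one, both C6 epimers | COC(OC)C1[C@@H](C(C)=C)CC=C(C)C1=O | intermediate
27 | (5R,6R)-6-(dimethoxymethyl)-2,6-dimethyl-5-(prop-1-en-2-yl)cyclohex-2-en-1-one | COC(OC)[C@@]1(C)[C@@H](C(C)=C)CC=C(C)C1=O | intermediate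
28 | (1S,2R)-2-(dimethoxymethyl)-2,4-dimethyl-3-oxocyclohex-4-en-1-yl acetate | COC(OC)[C@@]1(C)[C@@H](OC(C)=O)CC=C(C)C1=O | intermediate
29 | (1S,2R,3R)-2-(dimethoxymethyl)-3-hydroxy-2,4-dimethylcyclohex-4-en-1-yl acetate | COC(OC)[C@@]1(C)[C@@H](OC(C)=O)CC=C(C)[C@H]1O | intermediate
30 | (1S,2S,3R)-2-(dimethoxymethyl)-3-[(methoxycarbonyl)oxy]-2,4-dimethylcyclohex-4-en-1-yl acetate | COC(OC)[C@@]1(C)[C@@H](OC(C)=O)CC=C(C)[C@H]1OC(=O)OC | intermediate
31 | (1S,2R,5S)-2-(dimethoxymethyl)-2,4-dimethyl-5-(4,4,5,5-tetramethyl-1,3,2-dioxaborolan-2-yl)cyclohex-3-en-1-yl acetate | COC(OC)[C@@]1(C)[C@@H](OC(C)=O)C[C@H](B2OC(C)(C)C(C)(C)O2)C(C)=C1 | intermediate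
32 | (1S,2R,3S)-2-(dimethoxymethyl)-3-[(S)-hydroxy{(2S,3R,4R)-3-hydroxy-2-[(1E,3Z)-4-iodo-2-{[tri(propan-2-yl)silyloxy]methyl}buta-1,3-dien-1-yl]-4-methyl-5-oxooxolan-3-yl}methyl]-2,4-dimethylcyclohex-4-en-1-yl acetate | COC(OC)[C@@]1(C)[C@@H](OC(C)=O)CC=C(C)[C@@H]1[C@H](O)[C@]2(O)[C@@H](C)C(=O)O[C@H]2/C=C(\C=C/I)CO[Si](C(C)C)(C(C)C)C(C)C | intermediate
33 | C9 acetate of 32: (1S,2R,3S)-3-[(S)-acetoxy{(2S,3S,4R)-3-hydroxy-2-[(1E,3Z)-4-iodo-2-{[tri(propan-2-yl)silyloxy]methyl}buta-1,3-dien-1-yl]-4-methyl-5-oxooxolan-3-yl}methyl]-2-(dimethoxymethyl)-2,4-dimethylcyclohex-4-en-1-yl acetate | COC(OC)[C@@]1(C)[C@@H](OC(C)=O)CC=C(C)[C@@H]1[C@H](OC(C)=O)[C@]2(O)[C@@H](C)C(=O)O[C@H]2/C=C(\C=C/I)CO[Si](C(C)C)(C(C)C)C(C)C | intermediate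
34 | C2 aldehyde: (1S,2R,3S)-3-[(S)-acetoxy{(2S,3S,4R)-3-hydroxy-2-[(1E,3Z)-4-iodo-2-{[tri(propan-2-yl)silyloxy]methyl}buta-1,3-dien-1-yl]-4-methyl-5-oxooxolan-3-yl}methyl]-2-formyl-2,4-dimethylcyclohex-4-en-1-yl acetate | O=C[C@@]1(C)[C@@H](OC(C)=O)CC=C(C)[C@@H]1[C@H](OC(C)=O)[C@]2(O)[C@@H](C)C(=O)O[C@H]2/C=C(\C=C/I)CO[Si](C(C)C)(C(C)C)C(C)C | intermediate
35 | macrocyclic alcohol: target skeleton with 2-OH free, 9,14-di-O-acetyl, 8-OH, 16-O-TIPS; (1S,2S,7S,8S,9S,10S,14S,17R), 3Z,5E | O[C@H]1/C=C\C(CO[Si](C(C)C)(C(C)C)C(C)C)=C/[C@@H]2OC(=O)[C@H](C)[C@@]2(O)[C@@H](OC(C)=O)[C@H]2C(C)=CC[C@H](OC(C)=O)[C@]12C | intermediate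
36 | 16-O-TIPS ether of the target: 2,9,14-tri-O-acetyl, 8-OH; (1R,2S,7S,8S,9S,10S,14S,17R), 3Z,5E | CC(=O)O[C@H]1/C=C\C(CO[Si](C(C)C)(C(C)C)C(C)C)=C/[C@@H]2OC(=O)[C@H](C)[C@@]2(O)[C@@H](OC(C)=O)[C@H]2C(C)=CC[C@H](OC(C)=O)[C@]12C | intermediate
37 | CNP0215504.2: 2,9,14-tri-O-acetyl-8,16-dihydroxy briarane 7-lactone; (1R,2S,7S,8S,9S,10S,14S,17R), 3Z,5E | CC(=O)O[C@H]1/C=C\C(CO)=C/[C@@H]2OC(=O)[C@H](C)[C@@]2(O)[C@@H](OC(C)=O)[C@H]2C(C)=CC[C@H](OC(C)=O)[C@]12C | target

**Summary**

Total step count: 30. Longest linear sequence: 21 steps (steps 1–8, 12–18, 25–30).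

Steps most likely to fail:

- Step 13. What may go wrong: loss of Li2O from the β-oxido organolithium before CO2 capture, or electron transfer to the silylalkyne in competition with C–S cleavage. Fallback (no reductant; carbanion made by deprotonation): setting out from 15, the sulfide is oxidized with H2O2 and (NH4)6Mo7O24 (cat.) to the sulfone F1. Its O,O,C-trianion (n-BuLi, THF, −78 °C) is carbonated with CO2 and acidified with CF3CO2H as in step 13 to give the α-sulfonyl lactone F2. Desulfonylation with SmI2 in THF/MeOH returns the route to 18, which enters step 14.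
- Step 25. What may go wrong: steric retardation of bond formation between the two neopentyl-type carbons C9 and C10, so that protodeboronation or attack of the C9 borate on the lactone takes over. Fallback (Barbier allylation with a more nucleophilic, equilibrating allylmetal): setting out from 29, Appel bromination (CBr4, PPh3) gives the allylic bromide F3 (regio- and stereoisomers converge). Indium powder in THF/H2O with 23 then forms the allylindium, which should react through C10 on the methyl face by the same chair topology and return the route to 32.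
- Step 28. What may go wrong: poor facial selectivity at the C2 aldehyde during ring closure, giving mainly the 2R alcohol. Fallback (C2 set by ketone reduction instead of by the C–C bond formation): setting out from 35 as its C2-epimer mixture, oxidation with MnO2 gives the dienone F4. Reduction with NaBH4/CeCl3 (peripheral hydride delivery), or with BH3 and the matched Corey–Bakshi–Shibata oxazaborolidine, returns the route to 35.

Further compounds
F1 | step 13 | sulfone of 15 (phenylsulfonyl in place of phenylsulfanyl on C17), C5 epimers | C[C@@H](S(=O)(=O)c1ccccc1)[C@@](/C=C/C(O)(CO[Si](C(C)C)(C(C)C)C(C)C)C#C[Si](C)(C)C)(O)CO[Si](C)(C)C(C)(C)C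
F2 | step 13 | 17-phenylsulfonyl derivative of lactone 18, C17 epimers | C[Si](C)(C)C#C\C(CO[Si](C(C)C)(C(C)C)C(C)C)=C/[C@@H]1OC(=O)C(C)(S(=O)(=O)c2ccccc2)[C@@]1(O)CO[Si](C)(C)C(C)(C)C
F3 | step 25 | allylic bromide from 29 (bromine in place of the C10 hydroxyl, C10 epimers) | COC(OC)[C@@]1(C)[C@@H](OC(C)=O)CC=C(C)C1Br
F4 | step 28 | C2 ketone (dienone) of 35 | O=C1/C=C\C(CO[Si](C(C)C)(C(C)C)C(C)C)=C/[C@@H]2OC(=O)[C@H](C)[C@@]2(O)[C@@H](OC(C)=O)[C@H]2C(C)=CC[C@H](OC(C)=O)[C@]12C
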